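## Retrosynthetic overview

1. Feature: number ring B of the tetralin as C1 = carbinol, C4 = diarylmethine, with C5 = OMe on ring A. C4 is then a single carbon held between arene carbon C4a and methylene C3, and it carries the whole naphthol unit. C4 plus its naphthyl group is therefore a naphthylcarbene equivalent.
2. Key disconnection: C4 is excised from ring B. This leaves a 7-methoxyindan-1-one whose C3 already bears the C1 oxygen, and a 1-naphthyldiazomethane. In the forward sense C3–C4 and C4–C4a form in one operation with loss of N2.
3. The ketone that the insertion leaves at C3 is removed by enol triflate formation and formate reduction. The resulting C3=C4 alkene is hydrogenated from the face anti to C1–OSi, which places C4–naphthyl cis to C1–O.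
4. C1 is fixed early by lipase resolution of the 3-hydroxyindanone. The diazo partner comes from symmetric 1,8-dimethoxynaphthalene by formylation and demethylation of the OMe para to CHO.
5. Ring order: ring A with its five-membered ring, and the naphthalene, are bought. Ring B is the only ring made, by enlargement of the five-membered ring in the key step.

Key step: step 10

Assumption: the SMILES is read as (1S,4S), so C1–OH and C4–naphthyl are cis on ring B; target numbering (C1 to C8a) is used for ring B atoms in the Why lines from step 10 on.
Assumption: in step 13 a single antipode of the ligand is used; one test run with each antipode is to settle which one matches the substrate bias.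

## Route

Step 1
Reactants: 1 7-methoxyindan-1-one
Product: 2 (±)-3-bromo-7-methoxyindan-1-one
Conditions: NBS (1.05 equiv), AIBN (5 mol %), PhCF3, reflux
Reagents that add atoms: N-bromosuccinimide, O=C1CCC(=O)N1Br
Why: Wohl–Ziegler bromination, in which the bromine atom abstracts a hydrogen from C3, the only benzylic CH2 of 1, while the non-polar solvent and the low stationary Br2 level should hold back ionic bromination of the anisole ring and of C2; the new centre is racemic at this stage.

Step 2
Reactants: 2 (±)-3-bromo-7-methoxyindan-1-one
Product: 3 (±)-3-hydroxy-7-methoxyindan-1-one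
Conditions: Ag2CO3 (0.6 equiv), acetone–H2O 4:1, 23 °C, dark
Reagents that add atoms: water, O
Why: Silver-assisted SN1 hydrolysis of a secondary benzylic bromide, with the insoluble carbonate taking up HBr without being basic enough to drive E1cB loss of HBr to the indenone.

Step 3
Reactants: 3 (±)-3-hydroxy-7-methoxyindan-1-one
Product: 4 (S)-3-hydroxy-7-methoxyindan-1-one
Conditions: immobilised Burkholderia cepacia lipase, vinyl acetate (3 equiv), MTBE, 30 °C, stopped just past half conversion; chromatography
Reagents that add atoms: none
Why: Lipase-catalysed kinetic resolution by irreversible acyl transfer, known for 3-hydroxyindan-1-ones, in which the empirical size rule for secondary carbinols (aryl side large, CH2C=O side medium) predicts acetylation of the R alcohol, so that the S alcohol, which becomes C1 of the target, is left behind and gains in enantiomeric purity when the run is taken just past half conversion.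

Step 4
Reactants: 4 (S)-3-hydroxy-7-methoxyindan-1-one
Product: 5 (S)-3-(tert-butyldimethylsilyloxy)-7-methoxyindan-1-one
Conditions: TBSCl (1.2 equiv), imidazole (2.5 equiv), DMF, 0 → 23 °C
Reagents that add atoms: tert-butyldimethylsilyl chloride, CC(C)(C)[Si](C)(C)Cl
Why: Imidazole-promoted O-silylation, mild enough for a β-hydroxy ketone and without any bond change at the stereocentre.

Step 5
Reactants: 6 1,8-dimethoxynaphthalene
Product: 8 4,5-dimethoxy-1-naphthaldehyde, via iminium chloride 7 (not isolated)
Conditions: POCl3 (1.5 equiv), DMF, 0 → 90 °C; then ice–H2O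
Reagents that add atoms: N,N-dimethylformamide, CN(C)C=O; water, O
Why: Vilsmeier–Haack formylation, which on the mirror-symmetric diether has only one kind of para (α) position to attack, this being electronically the most activated and less crowded than the ortho position, so that a single aldehyde is expected.

Step 6
Reactants: 8 4,5-dimethoxy-1-naphthaldehyde
Product: 9 4-hydroxy-5-methoxy-1-naphthaldehyde
Conditions: NaSEt (1.5 equiv), DMF, 100 °C; then 1 M HCl
Reagents that add atoms: none
Why: Thiolate SN2 demethylation of an aryl methyl ether is steered by leaving-group quality, and only the C4 naphthoxide is para-conjugated to the formyl group (a vinylogous carboxylate) whereas the C5 oxygen in the other ring is barely conjugated to it, while the anion formed protects the remaining OMe from a second attack.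

Step 7
Reactants: 9 4-hydroxy-5-methoxy-1-naphthaldehyde
Product: 10 5-methoxy-4-(triisopropylsilyloxy)-1-naphthaldehyde
Conditions: TIPSOTf (1.2 equiv), 2,6-lutidine (2 equiv), CH2Cl2, 0 → 23 °C
Reagents that add atoms: triisopropylsilyl triflate, CC(C)[Si](OS(=O)(=O)C(F)(F)F)(C(C)C)C(C)C
Why: O-silylation with the silyl triflate, needed because the naphthol is crowded by and hydrogen-bonded to the peri OMe; TIPS is chosen since it should withstand hydrazine, amide base and warm amine formate and still leave with fluoride together with TBS in the last step.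

Step 8
Reactants: 10 5-methoxy-4-(triisopropylsilyloxy)-1-naphthaldehyde
Product: 11 (E)-5-methoxy-4-(triisopropylsilyloxy)-1-naphthaldehyde hydrazone
Conditions: N2H4·H2O (10 equiv), EtOH–THF, 0 → 23 °C
Reagents that add atoms: hydrazine (as hydrate), NN
Why: Hydrazone condensation with a large excess of hydrazine to suppress azine formation, the free hydrazone being preferred to a sulfonylhydrazone because it can be dehydrogenated at 0 °C without base or heat, neither of which the Lewis acid and the β-silyloxy ketone of step 10 would tolerate.

Step 9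
Reactants: 11 (E)-5-methoxy-4-(triisopropylsilyloxy)-1-naphthaldehyde hydrazone
Product: 12 1-(diazomethyl)-5-methoxy-4-(triisopropylsilyloxy)naphthalene, kept as a cold CH2Cl2 solution and used at once
Conditions: activated MnO2 (8 equiv), MgSO4, CH2Cl2, 0 °C, 30 min; cold filtration through Celite; storage over 4 Å MS at −20 °C
Reagents that add atoms: none
Why: Dehydrogenation of an aldehyde hydrazone with activated MnO2, a known entry to aryldiazomethanes, after which filtration removes all inorganic matter and leaves a neutral, dry solution fit for a Lewis acid-catalysed reaction.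

Step 10
Reactants: 5 (S)-3-(tert-butyldimethylsilyloxy)-7-methoxyindan-1-one; 12 1-(diazomethyl)-5-methoxy-4-(triisopropylsilyloxy)naphthalene
Product: 14 (4S)-4-(tert-butyldimethylsilyloxy)-8-methoxy-1-[5-methoxy-4-(triisopropylsilyloxy)naphthalen-1-yl]-3,4-dihydronaphthalen-2(1H)-one as a labile epimer pair at the naphthyl-bearing carbon, via diazonium alkoxide 13 (not isolated)
Conditions: Sc(OTf)3 (15 mol %), 4 Å MS, CH2Cl2–toluene, slow addition of 12 (1.3 equiv) at −78 °C, then → −20 °C
Reagents that add atoms: none
Why: Sc(OTf)3 binds the indanone carbonyl of 5, helped by the adjacent 7-OMe through a six-membered chelate, the nucleophilic diazo carbon of 12 adds to give diazonium alkoxide 13 (C3–C4 formed), and the aryl carbon ortho to OMe shifts onto the diazonium carbon as N2 departs (C4–C4a formed). The closest known reaction type is the Lewis acid-catalysed Büchner–Curtius–Schlotterbeck homologation of cyclic ketones with aryldiazomethanes, together with the aryl-migrating diazoalkane ring expansions of 1-indanones to 2-tetralones and of isatins to 4-arylquinolinones. Ring B is closed not by an end-to-end cyclisation but by ring enlargement, the five-membered ring becoming six-membered through a Tiffeneau–Demjanov-type 1,2-shift. The new C4–H centre lies between two arenes and the ketone, is configurationally labile and carries no stereochemical weight because step 11 flattens it, whereas C1 is remote from every bond change and is retained. The step needs aryl rather than CH2 migration, ketone rather than epoxide and a single insertion: the ortho-methoxy aryl carbon has the higher migratory aptitude, the strongly donor-substituted naphthyl group makes N2 loss cation-like so that aptitude rather than rotamer population decides and any spiro-epoxide should re-ionise at the naphthylic carbon and drain to 14, and the crowded α,α-diaryl ketone 14 should accept a second bulky diazo molecule far more slowly than chelate-activated 5. Slow addition at low temperature keeps the stationary concentration of 12 small, which limits azine formation and spares the β-silyloxy group.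

Step 11
Reactants: 14 (4S)-4-(tert-butyldimethylsilyloxy)-8-methoxy-1-[5-methoxy-4-(triisopropylsilyloxy)naphthalen-1-yl]-3,4-dihydronaphthalen-2(1H)-one
Product: 16 (4S)-4-(tert-butyldimethylsilyloxy)-8-methoxy-1-[5-methoxy-4-(triisopropylsilyloxy)naphthalen-1-yl]-3,4-dihydronaphthalen-2-yl trifluoromethanesulfonate, via potassium enolate 15 (not isolated)
Conditions: KHMDS (1.05 equiv, added slowly), THF, −78 °C; then 2-[N,N-bis(trifluoromethylsulfonyl)amino]-5-chloropyridine (1.2 equiv), −78 → −40 °C; aq NH4Cl
Reagents that add atoms: 2-[N,N-bis(trifluoromethylsulfonyl)amino]-5-chloropyridine, FC(F)(F)S(=O)(=O)N(c1ccc(Cl)cn1)S(=O)(=O)C(F)(F)F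
Why: Regioselective enolate O-sulfonylation, in which C4–H, flanked by two arenes and the carbonyl, is more acidic than C2–H2 by several pK units, so that slow addition of one equivalent of base should give only the conjugated C3=C4 enolate 15, which has no pathway to expel the C1 silyloxy group, before the reactive pyridyl triflimide traps it on oxygen at low temperature.

Step 12
Reactants: 16 (4S)-4-(tert-butyldimethylsilyloxy)-8-methoxy-1-[5-methoxy-4-(triisopropylsilyloxy)naphthalen-1-yl]-3,4-dihydronaphthalen-2-yl trifluoromethanesulfonate
Product: 17 (1S)-1-(tert-butyldimethylsilyloxy)-5-methoxy-4-[5-methoxy-4-(triisopropylsilyloxy)naphthalen-1-yl]-1,2-dihydronaphthalene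
Conditions: Pd(OAc)2 (5 mol %), PPh3 (12 mol %), HCO2H (2 equiv), Et3N (3 equiv), DMF, 50 °C
Reagents that add atoms: none
Why: Palladium-catalysed formate reduction of an enol triflate (oxidative addition to zerovalent palladium, exchange of triflate for formate, decarboxylation, C–H reductive elimination), run with amine in excess over HCO2H so that the benzylic, homoallylic silyl ether is never exposed to acid.

Step 13
Reactants: 17 (1S)-1-(tert-butyldimethylsilyloxy)-5-methoxy-4-[5-methoxy-4-(triisopropylsilyloxy)naphthalen-1-yl]-1,2-dihydronaphthalene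
Product: 18 (1S,4S)-1-(tert-butyldimethylsilyloxy)-5-methoxy-4-[5-methoxy-4-(triisopropylsilyloxy)naphthalen-1-yl]-1,2,3,4-tetrahydronaphthalene (1,4-cis)
Conditions: [Ir(cod)(tBu-PHOX)]BArF (3 mol %, whichever enantiomer is matched to 17; BArF = tetrakis[3,5-bis(trifluoromethyl)phenyl]borate), K3PO4 (10 mol %), H2 (50 bar), CH2Cl2, 25 °C
Reagents that add atoms: none
Why: Iridium N,P-ligand-catalysed asymmetric hydrogenation of an unfunctionalised trisubstituted aryl alkene of the 1-substituted 3,4-dihydronaphthalene class, in which syn delivery of H2 to the ring face opposite the pseudoaxial C1–OTBS group pushes the naphthyl group onto the face of the oxygen and sets C4 as S (1,4-cis), catalyst preference and substrate bias being chosen to reinforce each other.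

Step 14
Reactants: 18 (1S,4S)-1-(tert-butyldimethylsilyloxy)-5-methoxy-4-[5-methoxy-4-(triisopropylsilyloxy)naphthalen-1-yl]-1,2,3,4-tetrahydronaphthalene
Product: 19 (1S,4S)-4-(4-hydroxy-5-methoxynaphthalen-1-yl)-5-methoxy-1,2,3,4-tetrahydronaphthalen-1-ol
Conditions: TBAF (3 equiv), AcOH (3 equiv), THF, 0 → 23 °C
Reagents that add atoms: none
Why: Fluoride-induced cleavage of both silyl ethers in one operation, buffered with acetic acid so that the electron-rich naphthoxide is protonated at once, under conditions that neither ionise C1–O nor deprotonate C4–H.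

## Compound list

1 | 7-methoxyindan-1-one | COc1cccc2c1C(=O)CC2 | starting material
2 | (±)-3-bromo-7-methoxyindan-1-one | COc1cccc2c1C(=O)CC2Br | intermediate
3 | (±)-3-hydroxy-7-methoxyindan-1-one | COc1cccc2c1C(=O)CC2O | intermediate
4 | (S)-3-hydroxy-7-methoxyindan-1-one | COc1cccc2c1C(=O)C[C@@H]2O | intermediate
5 | (S)-3-(tert-butyldimethylsilyloxy)-7-methoxyindan-1-one | COc1cccc2c1C(=O)C[C@@H]2O[Si](C)(C)C(C)(C)C | intermediate
6 | 1,8-dimethoxynaphthalene | COc1cccc2cccc(OC)c12 | starting material
7 | [(4,5-dimethoxynaphthalen-1-yl)methylidene]dimethylammonium chloride (forms in the flask, not isolated) | C[N+](C)=Cc1ccc(OC)c2c(OC)cccc12.[Cl-] | intermediate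
8 | 4,5-dimethoxy-1-naphthaldehyde | O=Cc1ccc(OC)c2c(OC)cccc12 | intermediate
9 | 4-hydroxy-5-methoxy-1-naphthaldehyde | O=Cc1ccc(O)c2c(OC)cccc12 | intermediate
10 | 5-methoxy-4-(triisopropylsilyloxy)-1-naphthaldehyde | O=Cc1ccc(O[Si](C(C)C)(C(C)C)C(C)C)c2c(OC)cccc12 | intermediate
11 | (E)-5-methoxy-4-(triisopropylsilyloxy)-1-naphthaldehyde hydrazone | N/N=C/c1ccc(O[Si](C(C)C)(C(C)C)C(C)C)c2c(OC)cccc12 | intermediate
12 | 1-(diazomethyl)-5-methoxy-4-(triisopropylsilyloxy)naphthalene | [N-]=[N+]=Cc1ccc(O[Si](C(C)C)(C(C)C)C(C)C)c2c(OC)cccc12 | intermediate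
13 | diazonium alkoxide from addition of 12 to the carbonyl of 5, drawn without the scandium (forms in the flask, not isolated) | COc1cccc2c1C([O-])(C([N+]#N)c1ccc(O[Si](C(C)C)(C(C)C)C(C)C)c3c(OC)cccc13)C[C@@H]2O[Si](C)(C)C(C)(C)C | intermediate
14 | (4S)-4-(tert-butyldimethylsilyloxy)-8-methoxy-1-[5-methoxy-4-(triisopropylsilyloxy)naphthalen-1-yl]-3,4-dihydronaphthalen-2(1H)-one, labile epimers at C1 of the tetralone | COc1cccc2c1C(c1ccc(O[Si](C(C)C)(C(C)C)C(C)C)c3c(OC)cccc13)C(=O)C[C@@H]2O[Si](C)(C)C(C)(C)C | intermediate
15 | potassium enolate of 14, conjugated with both arenes (forms in the flask, not isolated) | COc1cccc2c1C(c1ccc(O[Si](C(C)C)(C(C)C)C(C)C)c3c(OC)cccc13)=C([O-])C[C@@H]2O[Si](C)(C)C(C)(C)C.[K+] | intermediate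
16 | (4S)-4-(tert-butyldimethylsilyloxy)-8-methoxy-1-[5-methoxy-4-(triisopropylsilyloxy)naphthalen-1-yl]-3,4-dihydronaphthalen-2-yl trifluoromethanesulfonate | COc1cccc2c1C(c1ccc(O[Si](C(C)C)(C(C)C)C(C)C)c3c(OC)cccc13)=C(OS(=O)(=O)C(F)(F)F)C[C@@H]2O[Si](C)(C)C(C)(C)C | intermediate
17 | (1S)-1-(tert-butyldimethylsilyloxy)-5-methoxy-4-[5-methoxy-4-(triisopropylsilyloxy)naphthalen-1-yl]-1,2-dihydronaphthalene | COc1cccc2c1C(c1ccc(O[Si](C(C)C)(C(C)C)C(C)C)c3c(OC)cccc13)=CC[C@@H]2O[Si](C)(C)C(C)(C)C | intermediate
18 | (1S,4S)-1-(tert-butyldimethylsilyloxy)-5-methoxy-4-[5-methoxy-4-(triisopropylsilyloxy)naphthalen-1-yl]-1,2,3,4-tetrahydronaphthalene | COc1cccc2c1[C@H](c1ccc(O[Si](C(C)C)(C(C)C)C(C)C)c3c(OC)cccc13)CC[C@@H]2O[Si](C)(C)C(C)(C)C | intermediate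
19 | (1S,4S)-4-(4-hydroxy-5-methoxynaphthalen-1-yl)-5-methoxy-1,2,3,4-tetrahydronaphthalen-1-ol | COc1cccc2c1[C@H](c1ccc(O)c3c(OC)cccc13)CC[C@@H]2O | target

## Step count and risks

Total step count: 14. Longest linear sequence: 10 steps (6 to 19, steps 5 to 14). The indanone arm (steps 1 to 4) is convergent and joins at step 10.

**Step 10 (ring expansion).**
- What may go wrong: addition of the bulky diazo carbon to a donor-deactivated aryl ketone may be slower than acid-induced decay of the electron-rich diazo compound (protonation, azine and stilbene formation).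
- Further leaks are migration of CH2 in place of the aryl carbon, a second insertion into the product ketone, and loss of silanol from the β-silyloxy ketone.
- Fallback: a stepwise semipinacol ring enlargement through a β-hydroxy selenide, a known one-carbon ring expansion of cyclic ketones. It sets out from aldehyde 10 and ketone 5 and comes back at 14.
- Aldehyde 10 is treated with PhSeH and ZnCl2 in CH2Cl2 to give the selenoacetal 1-[bis(phenylselanyl)methyl]-5-methoxy-4-(triisopropylsilyloxy)naphthalene F1.
- Selenium–lithium exchange with n-BuLi in THF at −78 °C gives [5-methoxy-4-(triisopropylsilyloxy)naphthalen-1-yl](phenylselanyl)methyllithium F2. This soft and weakly basic nucleophile adds to 5 to give the β-hydroxy selenide (3S)-3-(tert-butyldimethylsilyloxy)-7-methoxy-1-{[5-methoxy-4-(triisopropylsilyloxy)naphthalen-1-yl](phenylselanyl)methyl}indan-1-ol F3.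
- Activation of selenium with AgBF4 on alumina in CH2Cl2 turns PhSe into a leaving group at the naphthylic carbon. The same aryl 1,2-shift then delivers 14.

**Step 11 (enol triflate).**
- What may go wrong: kinetic deprotonation at the less hindered C2, followed by E1cB loss of silanolate and irreversible aromatisation of ring B to a naphthol.
- Fallback: no enolate is made at all. It sets out from 14 and comes back at 17, bypassing 16.
- Luche reduction (NaBH4, CeCl3·7H2O, MeOH, −40 °C), expected to deliver hydride anti to the naphthyl group, gives (4S)-4-(tert-butyldimethylsilyloxy)-8-methoxy-1-[5-methoxy-4-(triisopropylsilyloxy)naphthalen-1-yl]-1,2,3,4-tetrahydronaphthalen-2-ol F4.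
- MsCl and Et3N in CH2Cl2 at 0 °C give the corresponding methanesulfonate F5.
- DBU in warm toluene effects E2 elimination towards the doubly benzylic C4–H, which then stands anti to the mesylate. This gives the conjugated alkene 17.

**Step 13 (asymmetric hydrogenation).**
- What may go wrong: low turnover at an alkene carbon shielded by the perpendicular naphthyl ring and the peri OMe.
- Facial selectivity may be poor if rotation about the C4–naphthyl bond is slow, so that the benzo ring of the naphthyl group covers the wanted face in one rotamer.
- Acidic iridium hydrides may cause loss of silanol with aromatisation.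
- Fallback: C4 is fixed at the ketone stage and no alkene is made. It sets out from 14 and comes back at 18, bypassing steps 11 to 13.
- Noyori-type transfer hydrogenation under dynamic kinetic resolution is known for α-aryl cyclic ketones. The conditions are RuCl(p-cymene)(TsDPEN) with the antipode chosen by test, in HCO2H–Et3N at 25 °C.
- It exploits the rapid epimerisation of C4 and should funnel both epimers into the all-cis alcohol (1S,2R,4S)-4-(tert-butyldimethylsilyloxy)-8-methoxy-1-[5-methoxy-4-(triisopropylsilyloxy)naphthalen-1-yl]-1,2,3,4-tetrahydronaphthalen-2-ol F6.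
- 1,1'-Thiocarbonyldiimidazole and DMAP in CH2Cl2 give the O-(imidazol-1-ylthiocarbonyl) derivative F7.
- Barton–McCombie deoxygenation (Bu3SnH at high concentration, AIBN, toluene, 80 °C) removes the auxiliary carbinol centre and gives 18.

Further compounds
F1 | step 10 | 1-[bis(phenylselanyl)methyl]-5-methoxy-4-(triisopropylsilyloxy)naphthalene | C([Se]c1ccccc1)([Se]c1ccccc1)c1ccc(O[Si](C(C)C)(C(C)C)C(C)C)c2c(OC)cccc12
F2 | step 10 | [5-methoxy-4-(triisopropylsilyloxy)naphthalen-1-yl](phenylselanyl)methyllithium | [Li]C([Se]c1ccccc1)c1ccc(O[Si](C(C)C)(C(C)C)C(C)C)c2c(OC)cccc12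
F3 | step 10 | (3S)-3-(tert-butyldimethylsilyloxy)-7-methoxy-1-{[5-methoxy-4-(triisopropylsilyloxy)naphthalen-1-yl](phenylselanyl)methyl}indan-1-ol | COc1cccc2c1C(O)(C([Se]c1ccccc1)c1ccc(O[Si](C(C)C)(C(C)C)C(C)C)c3c(OC)cccc13)C[C@@H]2O[Si](C)(C)C(C)(C)C
F4 | step 11 | (4S)-4-(tert-butyldimethylsilyloxy)-8-methoxy-1-[5-methoxy-4-(triisopropylsilyloxy)naphthalen-1-yl]-1,2,3,4-tetrahydronaphthalen-2-ol | COc1cccc2c1C(c1ccc(O[Si](C(C)C)(C(C)C)C(C)C)c3c(OC)cccc13)C(O)C[C@@H]2O[Si](C)(C)C(C)(C)C
F5 | step 11 | (4S)-4-(tert-butyldimethylsilyloxy)-8-methoxy-1-[5-methoxy-4-(triisopropylsilyloxy)naphthalen-1-yl]-1,2,3,4-tetrahydronaphthalen-2-yl methanesulfonate | COc1cccc2c1C(c1ccc(O[Si](C(C)C)(C(C)C)C(C)C)c3c(OC)cccc13)C(OS(C)(=O)=O)C[C@@H]2O[Si](C)(C)C(C)(C)C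
F6 | step 13 | (1S,2R,4S)-4-(tert-butyldimethylsilyloxy)-8-methoxy-1-[5-methoxy-4-(triisopropylsilyloxy)naphthalen-1-yl]-1,2,3,4-tetrahydronaphthalen-2-ol | COc1cccc2c1[C@H](c1ccc(O[Si](C(C)C)(C(C)C)C(C)C)c3c(OC)cccc13)[C@H](O)C[C@@H]2O[Si](C)(C)C(C)(C)C
F7 | step 13 | O-{(1S,2R,4S)-4-(tert-butyldimethylsilyloxy)-8-methoxy-1-[5-methoxy-4-(triisopropylsilyloxy)naphthalen-1-yl]-1,2,3,4-tetrahydronaphthalen-2-yl} imidazole-1-carbothioate | COc1cccc2c1[C@H](c1ccc(O[Si](C(C)C)(C(C)C)C(C)C)c3c(OC)cccc13)[C@H](OC(=S)n1ccnc1)C[C@@H]2O[Si](C)(C)C(C)(C)C
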